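The dihydropyran ring is taken back to its C3=C4 chromene, whose ring atoms O1, C8a, C4a, C4, C3 and C2 (chroman numbering) form a 1-oxatriene. The key step builds that oxatriene from prenal and the single free, benzoyl-flanked phenol of a bis-MOM 2,4,6-trihydroxybenzophenone and closes it by oxa-6π electrocyclisation, forming C4a–C4 and then the O1–C2 bond in one operation. It exploits the non-stereogenic gem-dimethyl carbon C2 next to aryl oxygen O1: closure needs no stereocontrol, and the alkene it leaves lets the lone stereocentre C3 be set by Jacobsen epoxidation and benzylic hydrogenolysis. Deprotection and C6 prenylation finish the route.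

Key step: step 2

Remark on the chemistry: the stereodescriptor of the target corresponds to 3R (chroman numbering: O1, C2 gem-dimethyl, C3 carbinol, C4 methylene, C5 and C7 hydroxyls, C6 prenyl, C8 benzoyl), and the (R,R) catalyst in step 3 is chosen for this enantiomer.

Step 1
Reactants: 1 2,4,6-trihydroxybenzophenone
Product: 2 (2-hydroxy-4,6-bis(methoxymethoxy)phenyl)(phenyl)methanone
Conditions: MOMCl (2.2 equiv), K2CO3 (3 equiv), acetone, 0 °C to rt
Reagents that add atoms: chloromethyl methyl ether, COCCl
Why: Williamson-type O-alkylation (MOM protection) takes the para hydroxyl and one ortho hydroxyl, while the last ortho hydroxyl stays free because it is locked in the hydrogen bond to the benzoyl carbonyl, which singles out the phenol that will become O1.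

Step 2
Reactants: 2 (2-hydroxy-4,6-bis(methoxymethoxy)phenyl)(phenyl)methanone; 3 3-methylbut-2-enal (prenal)
Product: 5 [5,7-bis(methoxymethoxy)-2,2-dimethyl-2H-chromen-8-yl](phenyl)methanone, via ortho-quinone methide 4 (not isolated)
Conditions: 3 (2 equiv), ethylenediammonium diacetate (20 mol%), xylene, 140 °C
Reagents that add atoms: none
Why: The diamine salt turns prenal into an iminium ion, C3 of 2 (benzophenone numbering; ortho to the free hydroxyl and activated by three oxygen donors) adds to it, and loss of the amine gives ortho-quinone methide 4, a 1-oxatriene whose thermal disrotatory oxa-6π electrocyclisation joins the former phenol oxygen to the dimethyl-bearing terminus (O1–C2) and restores the aromatic ring. The closest known reaction type is the amine-promoted chromenylation of resorcinols and phloroglucinols with enals, a formal [3+3] annulation by Knoevenagel-type condensation and electrocyclisation. The pyran ring closes in a pericyclic six-electron mode (formally 6-endo), driven by rearomatisation. No stereocentre is formed, since C2 carries two methyl groups; the C3=C4 alkene that remains is the handle for step 3. The step needs C-attack ortho and not para to the hydroxyl and closure onto the oxygen beside the benzoyl group: only the ortho adduct can eliminate to a quinone methide, the para adduct is unproductive and reverts, and the other two oxygens are blocked as MOM ethers, so the one oxygen able to close is the one that must become O1.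

Step 3
Reactants: 5 [5,7-bis(methoxymethoxy)-2,2-dimethyl-2H-chromen-8-yl](phenyl)methanone
Product: 6 [(3R,4R)-3,4-epoxy-5,7-bis(methoxymethoxy)-2,2-dimethyl-3,4-dihydro-2H-chromen-8-yl](phenyl)methanone
Conditions: (R,R)-Jacobsen catalyst [(R,R)-N,N'-bis(3,5-di-tert-butylsalicylidene)cyclohexane-1,2-diaminato]MnCl (5 mol%), 4-phenylpyridine N-oxide (20 mol%), aq. NaOCl, Na2HPO4 buffer (pH 11.3), CH2Cl2, 0 °C; filtered through basic Al2O3 and used at once
Reagents that add atoms: sodium hypochlorite, [Na+].[O-]Cl
Why: Jacobsen–Katsuki epoxidation, for which 2,2-dimethylchromenes are a privileged cis-alkene class and which meets no free phenol or second alkene here; the (R,R) catalyst should deliver oxygen to the face that gives the (3R,4R) epoxide, which sets C3, and the basic buffered medium spares the acid-labile product.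

Step 4
Reactants: 6 [(3R,4R)-3,4-epoxy-5,7-bis(methoxymethoxy)-2,2-dimethyl-3,4-dihydro-2H-chromen-8-yl](phenyl)methanone
Product: 7 [(3R)-3-hydroxy-5,7-bis(methoxymethoxy)-2,2-dimethyl-3,4-dihydro-2H-chromen-8-yl](phenyl)methanone
Conditions: H2 (1 atm), Pd/C (10 wt% Pd, 5 mol%), K2CO3 (0.2 equiv), EtOAc, rt; stopped after 1 equiv H2
Reagents that add atoms: none
Why: Heterogeneous hydrogenolysis of a benzylic epoxide cleaves only the C4–O bond, which is benzylic and activated by the ortho and para oxygens, so the C3–O bond and the 3R configuration are untouched, while the twisted, doubly ortho-substituted benzophenone carbonyl and the MOM ethers should survive at one atmosphere.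

Step 5
Reactants: 7 [(3R)-3-hydroxy-5,7-bis(methoxymethoxy)-2,2-dimethyl-3,4-dihydro-2H-chromen-8-yl](phenyl)methanone
Product: 8 [(3R)-3,5,7-trihydroxy-2,2-dimethyl-3,4-dihydro-2H-chromen-8-yl](phenyl)methanone
Conditions: 3 M aq. HCl, MeOH, 45 °C
Reagents that add atoms: none
Why: Acid-catalysed acetal exchange with methanol (MOM cleavage) frees both phenols, and the chroman ether, the secondary alcohol and the ketone are stable to dilute acid, with C3 unable to epimerise.

Step 6
Reactants: 8 [(3R)-3,5,7-trihydroxy-2,2-dimethyl-3,4-dihydro-2H-chromen-8-yl](phenyl)methanone; 9 1-bromo-3-methylbut-2-ene (prenyl bromide)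
Product: 10 [(3R)-3,5,7-trihydroxy-2,2-dimethyl-6-(3-methylbut-2-en-1-yl)-3,4-dihydro-2H-chromen-8-yl](phenyl)methanone
Conditions: 9 (1.1 equiv), 10% aq. KOH, 0 °C; acidic work-up
Reagents that add atoms: none
Why: C-alkylation of a phloroglucinol-type phenoxide in water, where hydrogen bonding to the phenoxide oxygens favours attack through carbon; C6 is the only unsubstituted ring carbon and lies ortho to both phenoxides, and the C3 alcohol is not ionised under these conditions.

Compound list
1 | 2,4,6-trihydroxybenzophenone | O=C(c1ccccc1)c1c(O)cc(O)cc1O | starting material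
2 | (2-hydroxy-4,6-bis(methoxymethoxy)phenyl)(phenyl)methanone | O=C(c1ccccc1)c1c(O)cc(OCOC)cc1OCOC | intermediate
3 | 3-methylbut-2-enal (prenal) | CC(C)=CC=O | starting material
4 | ortho-quinone methide, (6Z)-2-benzoyl-3,5-bis(methoxymethoxy)-6-(3-methylbut-2-en-1-ylidene)cyclohexa-2,4-dien-1-one | O=C1C(C(=O)c2ccccc2)=C(OCOC)C=C(OCOC)/C1=C/C=C(C)C | intermediate
5 | [5,7-bis(methoxymethoxy)-2,2-dimethyl-2H-chromen-8-yl](phenyl)methanone | COCOc1cc(OCOC)c2c(c1C(=O)c1ccccc1)OC(C)(C)C=C2 | intermediate
6 | [(3R,4R)-3,4-epoxy-5,7-bis(methoxymethoxy)-2,2-dimethyl-3,4-dihydro-2H-chromen-8-yl](phenyl)methanone | COCOc1cc(OCOC)c2c(c1C(=O)c1ccccc1)OC(C)(C)[C@@H]1O[C@H]21 | intermediate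
7 | [(3R)-3-hydroxy-5,7-bis(methoxymethoxy)-2,2-dimethyl-3,4-dihydro-2H-chromen-8-yl](phenyl)methanone | COCOc1cc(OCOC)c2c(c1C(=O)c1ccccc1)OC(C)(C)[C@H](O)C2 | intermediate
8 | [(3R)-3,5,7-trihydroxy-2,2-dimethyl-3,4-dihydro-2H-chromen-8-yl](phenyl)methanone | O=C(c1ccccc1)c1c(O)cc(O)c2c1OC(C)(C)[C@H](O)C2 | intermediate
9 | 1-bromo-3-methylbut-2-ene (prenyl bromide) | CC(C)=CCBr | starting material
10 | [(3R)-3,5,7-trihydroxy-2,2-dimethyl-6-(3-methylbut-2-en-1-yl)-3,4-dihydro-2H-chromen-8-yl](phenyl)methanone | CC(C)=CCc1c(O)c2c(c(C(=O)c3ccccc3)c1O)OC(C)(C)[C@H](O)C2 | target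

Total step count: 6
Longest linear sequence: 6 steps (1 to 10)

Steps most likely to fail

Step 2. The hydrogen-bonded, hindered phenol may add too slowly to the iminium ion, so that self-condensation of the enal and unproductive attack through the para carbon consume the reagents. The fallback tethers the five-carbon unit through oxygen first. It sets out from 2: O-alkylation with 3-chloro-3-methylbut-1-yne (DBU, CuCl2 cat., MeCN, 0 °C) should give the aryl 1,1-dimethylpropargyl ether F1. Heating F1 (N,N-diethylaniline, 180 °C) should trigger an aromatic propargyl Claisen rearrangement to the only free ortho carbon, a 1,5-hydrogen shift and the same oxa-6π closure. It comes back to the route at 5.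

Step 6. O-alkylation and a second C-alkylation with loss of aromaticity may compete with the single C-alkylation wanted. The fallback delivers the prenyl group by sigmatropic shift from oxygen and sets out from 8. The hydroxyl at C5, which is not hydrogen-bonded and is the most acidic, should be alkylated selectively with 3-chloro-3-methylbut-1-yne (K2CO3, KI, CuI cat., acetone, 50 °C) to the 5-O-(1,1-dimethylpropargyl) ether F2. Semi-hydrogenation (H2, Lindlar catalyst Pd/CaCO3 poisoned with Pb(OAc)2, quinoline, EtOAc) should give the 5-O-(1,1-dimethylallyl) ether F3. Aromatic Claisen rearrangement of F3 (toluene, 110 °C) should move the allyl unit with allylic inversion to C6, the only free ortho position. It comes back to the route at 10.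

Step 4. The labile epoxide may isomerise by hydride shift before it is hydrogenolysed, or the benzophenone carbonyl may be over-reduced on the catalyst. The fallback turns the isomerisation into the planned path and sets the stereocentre by ketone reduction; it sets out from 6, whose enantiomeric purity then no longer matters. Meinwald rearrangement (MgBr2·OEt2, CH2Cl2, 0 °C; ionisation at C4 and 1,2-hydride shift from C3) should give the chroman-3-one F4. Corey–Bakshi–Shibata reduction of F4 ((S)-Me-CBS oxazaborolidine, BH3·SMe2, THF, −20 °C), with the quaternary C2 side as the large group, should give the 3R alcohol; the hindered diaryl ketone is expected to react more slowly. It comes back to the route at 7.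

Further compounds
F1 | step 2 | [2-(2-methylbut-3-yn-2-yloxy)-4,6-bis(methoxymethoxy)phenyl](phenyl)methanone | C#CC(C)(C)Oc1cc(OCOC)cc(OCOC)c1C(=O)c1ccccc1
F2 | step 6 | [(3R)-3,7-dihydroxy-2,2-dimethyl-5-(2-methylbut-3-yn-2-yloxy)-3,4-dihydro-2H-chromen-8-yl](phenyl)methanone | O=C(c1ccccc1)c1c(O)cc(OC(C)(C)C#C)c2c1OC(C)(C)[C@H](O)C2
F3 | step 6 | [(3R)-3,7-dihydroxy-2,2-dimethyl-5-(2-methylbut-3-en-2-yloxy)-3,4-dihydro-2H-chromen-8-yl](phenyl)methanone | O=C(c1ccccc1)c1c(O)cc(OC(C)(C)C=C)c2c1OC(C)(C)[C@H](O)C2
F4 | step 4 | [5,7-bis(methoxymethoxy)-2,2-dimethyl-3-oxo-3,4-dihydro-2H-chromen-8-yl](phenyl)methanone | COCOc1cc(OCOC)c2c(c1C(=O)c1ccccc1)OC(C)(C)C(=O)C2
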